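The cyclohexenone is cut at C1–C2 and C3–C4, which excises the C2=C3 vinylene as acetylene. Because the carbinol carbon C5 is flanked by the two ring methylenes C4 and C6, what remains is a symmetric, prochiral cyclobutanone. C5 becomes C3 of a 3-silyloxy-3-(2-oxoalkyl)cyclobutan-1-one, assembled by aldol union of a linoleic-acid-derived methyl ketone with a cyclobutane-1,3-dione monoketal. A chiral zerovalent-nickel catalyst then inserts acetylene into one of the two enantiotopic C(=O)–CH2 bonds of the strained ring. This single operation forms both ring bonds, creates the enone and sets the C5 stereocentre. Desilylation completes the route.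

Key step: step 4

Assumption: 3,3-dimethoxycyclobutan-1-one (the mono(dimethyl ketal) of cyclobutane-1,3-dione) is taken as a catalogue building block; the chemistry is unchanged with the ethylene ketal.

Step 1
Reactants: 1 linoleic acid [(9Z,12Z)-octadeca-9,12-dienoic acid]
Product: 3 (10Z,13Z)-nonadeca-10,13-dien-2-one, via dilithium gem-diolate 2 (not isolated)
Conditions: MeLi (2.2 equiv), Et2O, 0 °C to rt; inverse quench into cold 1 M HCl
Reagents that add atoms: methyllithium, [Li]C
Why: Conversion of a carboxylic acid into a methyl ketone with two equivalents of an alkyllithium: the lithium carboxylate takes up one MeLi to give the stable gem-diolate 2, which releases the ketone only on hydrolysis, so over-addition should be avoided and the skipped Z,Z-diene is left alone.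

Step 2
Reactants: 3 (10Z,13Z)-nonadeca-10,13-dien-2-one; 4 3,3-dimethoxycyclobutan-1-one
Product: 7 (10Z,13Z)-1-[3,3-dimethoxy-1-(triethylsilyloxy)cyclobutyl]nonadeca-10,13-dien-2-one, via lithium enolate 5 (not isolated), via lithium aldolate 6 (not isolated)
Conditions: LiN(iPr)2 (1.05 equiv), THF, −78 °C; then 4, −78 °C; then TESOTf (1.2 equiv), −78 °C; aq NaHCO3
Reagents that add atoms: triethylsilyl trifluoromethanesulfonate, CC[Si](CC)(CC)OS(=O)(=O)C(F)(F)F
Why: Kinetic deprotonation at the methyl group gives the terminal enolate, whose aldol addition to the strain-activated ketone of 4 should be trapped cold as the triethylsilyl ether by O-silylation of the tertiary lithium alkoxide before retro-aldol can intervene; no stereocentre arises because the carbinol carbon carries two identical ring arms.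

Step 3
Reactants: 7 (10Z,13Z)-1-[3,3-dimethoxy-1-(triethylsilyloxy)cyclobutyl]nonadeca-10,13-dien-2-one
Product: 8 3-[(10Z,13Z)-2-oxononadeca-10,13-dien-1-yl]-3-(triethylsilyloxy)cyclobutan-1-one
Conditions: PPTS (10 mol%), acetone/H2O (20:1), rt
Reagents that add atoms: water, O
Why: Buffered acid hydrolysis of the acyclic dimethyl ketal should spare the tertiary triethylsilyl ether, and the absence of base avoids E1cB loss of the β-silyloxy group from the cyclobutanone.

Step 4
Reactants: 8 3-[(10Z,13Z)-2-oxononadeca-10,13-dien-1-yl]-3-(triethylsilyloxy)cyclobutan-1-one; 9 acetylene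
Product: 10 (5S)-5-[(10Z,13Z)-2-oxononadeca-10,13-dien-1-yl]-5-(triethylsilyloxy)cyclohex-2-en-1-one
Conditions: Ni(cod)2 (10 mol%), BINOL-derived N,N-bis(1-phenylethyl)phosphoramidite (20 mol%; axis and both benzylic centres of like configuration, enantiomer chosen to give (5S)-10), toluene, 60 °C, acetylene (about 2 equiv) admitted over 8 h as a dilute stream in argon
Reagents that add atoms: none
Why: Proposed new method: zerovalent nickel binds the strained ketone of 8 together with acetylene and couples them oxidatively to a spiro oxanickelacyclopentene (first bond, alkyne carbon to C1), strain-driven β-carbon elimination then moves one ring CH2 from C1 to nickel to give a seven-membered nickelacycle, and C(sp2)–C(sp3) reductive elimination forms the second bond and returns the catalyst. The closest known reaction type is the nickel-catalysed intermolecular insertion of internal alkynes into cyclobutanones to give cyclohex-2-enones, which has not been shown with acetylene itself or as an enantioselective intermolecular desymmetrisation. The six-membered ring is closed by ring-contracting reductive elimination from the seven-membered divalent-nickel metallacycle, a formal [4+2] ring expansion of the four-membered ring. The only stereocentre, C5 of 10, comes from prochiral C3 of 8 and is controlled by the chiral phosphoramidite on nickel, which must direct β-carbon elimination to the C1–CH2 bond of the methylene that is pro-S at C3 to give (5S)-10. The step needs this enantiotopic-bond selectivity, chemoselectivity for the cyclobutanone over the unstrained side-chain ketone and the skipped diene, and cross- over homo-coupling of acetylene: the unlike C3 substituents (compact OSiEt3 against the CH2C(=O)R arm) fix the orientation of the spiro metallacycle so that the ligand has only to choose between two methylenes, ring strain reserves C–C cleavage for the four-membered ketone, and a bulky monodentate ligand with slow acetylene feed keeps a second alkyne off nickel. The silyl ether blocks retro-aldol opening and disfavours β-oxygen elimination from the alkylnickel intermediate.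

Step 5
Reactants: 10 (5S)-5-[(10Z,13Z)-2-oxononadeca-10,13-dien-1-yl]-5-(triethylsilyloxy)cyclohex-2-en-1-one
Product: 11 (5S)-5-hydroxy-5-[(10Z,13Z)-2-oxononadeca-10,13-dien-1-yl]cyclohex-2-en-1-one
Conditions: HF·pyridine, pyridine, THF, 0 °C
Reagents that add atoms: none
Why: Buffered fluoride-mediated Si–O cleavage should free the tertiary alcohol without the stronger acid or base that would dehydrate the β-hydroxy enone to a phenol or open it by retro-aldol, and C5 is not touched.

Compound list
1 | linoleic acid, (9Z,12Z)-octadeca-9,12-dienoic acid | CCCCC/C=C\C/C=C\CCCCCCCC(=O)O | starting material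
2 | dilithium (10Z,13Z)-nonadeca-10,13-diene-2,2-diolate | CCCCC/C=C\C/C=C\CCCCCCCC(C)(O[Li])O[Li] | intermediate (not isolated)
3 | (10Z,13Z)-nonadeca-10,13-dien-2-one | CCCCC/C=C\C/C=C\CCCCCCCC(C)=O | intermediate
4 | 3,3-dimethoxycyclobutan-1-one | COC1(OC)CC(=O)C1 | starting material
5 | lithium (10Z,13Z)-nonadeca-1,10,13-trien-2-olate (terminal enolate of 3) | CCCCC/C=C\C/C=C\CCCCCCCC(=C)O[Li] | intermediate (not isolated)
6 | lithium 3,3-dimethoxy-1-[(10Z,13Z)-2-oxononadeca-10,13-dien-1-yl]cyclobutan-1-olate | CCCCC/C=C\C/C=C\CCCCCCCC(=O)CC1(O[Li])CC(OC)(OC)C1 | intermediate (not isolated)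
7 | (10Z,13Z)-1-[3,3-dimethoxy-1-(triethylsilyloxy)cyclobutyl]nonadeca-10,13-dien-2-one | CCCCC/C=C\C/C=C\CCCCCCCC(=O)CC1(O[Si](CC)(CC)CC)CC(OC)(OC)C1 | intermediate
8 | 3-[(10Z,13Z)-2-oxononadeca-10,13-dien-1-yl]-3-(triethylsilyloxy)cyclobutan-1-one | CCCCC/C=C\C/C=C\CCCCCCCC(=O)CC1(O[Si](CC)(CC)CC)CC(=O)C1 | intermediate
9 | acetylene | C#C | starting material
10 | (5S)-5-[(10Z,13Z)-2-oxononadeca-10,13-dien-1-yl]-5-(triethylsilyloxy)cyclohex-2-en-1-one | CCCCC/C=C\C/C=C\CCCCCCCC(=O)C[C@@]1(O[Si](CC)(CC)CC)CC=CC(=O)C1 | intermediate
11 | (5S)-5-hydroxy-5-[(10Z,13Z)-2-oxononadeca-10,13-dien-1-yl]cyclohex-2-en-1-one | CCCCC/C=C\C/C=C\CCCCCCCC(=O)C[C@@]1(O)CC=CC(=O)C1 | target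

Total step count: 5. Longest linear sequence: 5 steps (1 → 3 → 7 → 8 → 10 → 11).

Steps most likely to fail

Step 4 (Proposed new method). Three processes may defeat it:
- cyclo-oligomerisation of acetylene at nickel may outrun the ketone–alkyne coupling;
- the catalyst may discriminate poorly between the two enantiotopic C–C bonds;
- β-oxygen elimination may occur from the alkylnickel intermediate.

The fallback uses known chemistry only, sets out from 3 and returns at 11. The ring is taken from commercial cis,cis-cyclohexane-1,3,5-triol and the stereocentre is set by an enzymatic desymmetrisation.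
- The triol is bis-silylated (TBSCl, imidazole, DMF; statistical, other ethers recycled) to cis,cis-3,5-bis(tert-butyldimethylsilyloxy)cyclohexan-1-ol F1 and oxidised (DMSO, (COCl)2, Et3N) to the meso ketone F2.
- Lithium enolate 5, made from 3 as in step 2, should add to F2 at −78 °C by equatorial attack to give the meso aldol F3 (tertiary OH trans to both silyloxy groups; the epimer is removed by chromatography).
- HF·pyridine should give the meso triol F4, and Ac2O/pyridine should acetylate only the two secondary hydroxyls to give the diacetate F5.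
- Candida antarctica lipase B in pH 7 buffer should hydrolyse the (R)-configured acetate, in line with the usual preference of lipases, leaving the monoacetate F6 [(S)-acetate, (R)-alcohol].
- Oxidation of the free secondary alcohol (DMSO, (COCl)2; Et3N, −78 to 0 °C) gives the β-acetoxy ketone F7, which should lose acetic acid under the same amine to give 11.

The enone is thus formed by E1cB loss of acetate and not by a dehydrogenation, which the second ketone would not allow.

Step 2. Proton exchange may erode the regiochemistry of the enolate, the aldolate may revert before it is silylated, or O-silylation of the hindered alkoxide may stay incomplete. The fallback sets out from 3 and returns at 7; it separates the three events.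
- 3 is converted (LiN(iPr)2, TMSCl, THF, −78 °C) into the isolable terminal silyl enol ether (10Z,13Z)-2-(trimethylsilyloxy)nonadeca-1,10,13-triene F8.
- MeLi (THF, 0 °C) regenerates enolate 5 from F8 regiospecifically and free of amine; addition to 4 at −78 °C and a cold AcOH quench should give the isolated aldol (10Z,13Z)-1-(1-hydroxy-3,3-dimethoxycyclobutyl)nonadeca-10,13-dien-2-one F9.
- F9 is silylated in a separate operation (TESOTf, 2,6-lutidine, CH2Cl2, −78 °C) to give 7.

Step 3. The silyl ether may be lost under the acid, or hydrolysis of the strained ketal may be slow. The fallback sets out from 7 and returns at 8. Both groups are removed on purpose (1 M HCl, THF, 0 °C) to give 3-hydroxy-3-[(10Z,13Z)-2-oxononadeca-10,13-dien-1-yl]cyclobutan-1-one F10. The tertiary alcohol is then silylated again under cold, weakly basic conditions (TESOTf, 2,6-lutidine, CH2Cl2, −78 °C) that should not trigger retro-aldol opening, to give 8.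

Further compounds
F1 | step 4 | cis,cis-3,5-bis(tert-butyldimethylsilyloxy)cyclohexan-1-ol | O[C@@H]1C[C@H](O[Si](C)(C)C(C)(C)C)C[C@H](O[Si](C)(C)C(C)(C)C)C1
F2 | step 4 | cis-3,5-bis(tert-butyldimethylsilyloxy)cyclohexan-1-one (meso) | O=C1C[C@H](O[Si](C)(C)C(C)(C)C)C[C@H](O[Si](C)(C)C(C)(C)C)C1
F3 | step 4 | (10Z,13Z)-1-[cis-3,5-bis(tert-butyldimethylsilyloxy)-1-hydroxycyclohexyl]nonadeca-10,13-dien-2-one, meso, 1-OH trans to both silyloxy groups | CCCCC/C=C\C/C=C\CCCCCCCC(=O)C[C@@]1(O)C[C@@H](O[Si](C)(C)C(C)(C)C)C[C@@H](O[Si](C)(C)C(C)(C)C)C1
F4 | step 4 | (10Z,13Z)-1-(1,cis-3,5-trihydroxycyclohexyl)nonadeca-10,13-dien-2-one, meso, 1-OH trans to the 3- and 5-OH | CCCCC/C=C\C/C=C\CCCCCCCC(=O)C[C@@]1(O)C[C@@H](O)C[C@@H](O)C1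
F5 | step 4 | 3,5-diacetate of F4 (meso) | CCCCC/C=C\C/C=C\CCCCCCCC(=O)C[C@@]1(O)C[C@@H](OC(C)=O)C[C@@H](OC(C)=O)C1
F6 | step 4 | monoacetate of F4 with the acetate on the (S)-carbinol and the free secondary hydroxyl on the (R)-carbinol | CCCCC/C=C\C/C=C\CCCCCCCC(=O)C[C@@]1(O)C[C@@H](OC(C)=O)C[C@@H](O)C1
F7 | step 4 | 3-acetoxy-5-hydroxy-5-[(10Z,13Z)-2-oxononadeca-10,13-dien-1-yl]cyclohexan-1-one, acetate trans to the tertiary hydroxyl | CCCCC/C=C\C/C=C\CCCCCCCC(=O)C[C@@]1(O)C[C@@H](OC(C)=O)CC(=O)C1
F8 | step 2 | (10Z,13Z)-2-(trimethylsilyloxy)nonadeca-1,10,13-triene | CCCCC/C=C\C/C=C\CCCCCCCC(=C)O[Si](C)(C)C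
F9 | step 2 | (10Z,13Z)-1-(1-hydroxy-3,3-dimethoxycyclobutyl)nonadeca-10,13-dien-2-one | CCCCC/C=C\C/C=C\CCCCCCCC(=O)CC1(O)CC(OC)(OC)C1
F10 | step 3 | 3-hydroxy-3-[(10Z,13Z)-2-oxononadeca-10,13-dien-1-yl]cyclobutan-1-one | CCCCC/C=C\C/C=C\CCCCCCCC(=O)CC1(O)CC(=O)C1
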